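## Retrosynthetic overview

1. Target ⇐ 2'-hydroxychalcone, in one pot: Tl(NO3)3-mediated 1,2-shift of ring B from Cβ to Cα (the isoflavone-synthase step), acid closure of ring C through the only free ring A phenol, and loss of three MOM (CH2OCH3) groups.
2. Chalcone ⇐ Claisen–Schmidt condensation of a ring A acetophenone with a ring B/D chromene aldehyde.
3. Ring D ⇐ DDQ dehydrogenative cyclisation of 5-prenyl-2,4-dihydroxybenzaldehyde (o-quinone methide, oxa-6π closure), the prenyl-to-dimethylpyran step of biosynthesis; the prenyl group comes from 2-methylbut-3-en-2-ol.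
4. Ring A ketone ⇐ 2,6-dihydroxyacetophenone by Elbs hydroxylation, selective bis-MOM protection, iodination, and B-alkyl Suzuki coupling with the same C5 alcohol.
5. Ring order: D first (on the aldehyde), C last; rings A and B are the two benzenoid starting materials.

Assumption: the target has no stereocentre and is achiral, so the only stereo-elements to control are the E olefin of the chalcone and the ring-fixed Z olefin of the chromene.

## Route

Step 1
Reactants: 1 1-(2,6-dihydroxyphenyl)ethanone
Product: 3 1-(2,3,6-trihydroxyphenyl)ethanone, via aryl sulfate 2 (not isolated)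
Conditions: K2S2O8 (1.0 equiv), 10% aq. KOH, 0 °C to rt, 24 h; then HCl to pH 1, Na2SO3, 90 °C, 30 min
Reagents that add atoms: potassium peroxodisulfate, K2S2O8, [K+].[K+].[O-]S(=O)(=O)OOS(=O)(=O)[O-]
Why: Elbs persulfate oxidation, in which the phenolate is attacked by peroxodisulfate para to one O⁻ (C3 and C5 are equivalent by symmetry) and the resulting aryl sulfate, which shields the new oxygen from over-oxidation, is hydrolysed by acid.

Step 2
Reactants: 3 1-(2,3,6-trihydroxyphenyl)ethanone
Product: 4 1-[2-hydroxy-3,6-bis(methoxymethoxy)phenyl]ethanone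
Conditions: MOMCl (2.1 equiv), i-Pr2NEt (2.5 equiv), CH2Cl2, 0 °C to rt, 6 h
Reagents that add atoms: chloromethyl methyl ether (MOMCl), COCCl
Why: Selective Williamson-type O-alkylation, because the 3-OH is not hydrogen bonded and the 6-OH is unhindered, whereas the 2-OH sits between the acetyl group and the new 3-OMOM group and stays locked in the hydrogen bond to the carbonyl, so it alone remains free to become O1.

Step 3
Reactants: 4 1-[2-hydroxy-3,6-bis(methoxymethoxy)phenyl]ethanone
Product: 5 1-[2-hydroxy-5-iodo-3,6-bis(methoxymethoxy)phenyl]ethanone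
Conditions: NIS (1.05 equiv), DMF, 0 °C to rt, dark, 3 h
Reagents that add atoms: N-iodosuccinimide (NIS), O=C1CCC(=O)N1I
Why: Electrophilic aromatic iodination at C5, which is para to the free OH and ortho to the 6-OMOM group, while the only other free position (C4) is para to the acetyl group and deactivated.

Step 4
Reactants: 5 1-[2-hydroxy-5-iodo-3,6-bis(methoxymethoxy)phenyl]ethanone; 6 2-methylbut-3-en-2-ol
Product: 8 1-[2-hydroxy-5-(3-hydroxy-3-methylbutyl)-3,6-bis(methoxymethoxy)phenyl]ethanone, via alkylborane 7 (not isolated)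
Conditions: 6 (1.6 equiv), 9-BBN (1.5 equiv), THF, 0 °C to rt, 4 h; then 5, Pd(dppf)Cl2 (5 mol %), 3 M aq. K3PO4 (3 equiv), DMF, 60 °C, 12 h
Reagents that add atoms: none
Why: Anti-Markovnikov hydroboration of the terminal olefin with 9-BBN followed by B-alkyl Suzuki–Miyaura coupling delivers the saturated tertiary-alcohol side chain in one operation, and the ketone, phenol and MOM ethers tolerate the mild aqueous base.

Step 5
Reactants: 9 2,4-dihydroxybenzaldehyde; 6 2-methylbut-3-en-2-ol
Product: 10 2,4-dihydroxy-5-(3-methylbut-2-en-1-yl)benzaldehyde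
Conditions: 6 (1.2 equiv), BF3·OEt2 (0.5 equiv), dioxane, rt, 6 h; chromatography
Reagents that add atoms: none
Why: Friedel–Crafts nuclear prenylation, in which BF3 ionises the tertiary allylic alcohol to the dimethylallyl cation and this attacks the less hindered C5 (ortho to 4-OH, para to 2-OH) in preference to C3 between the two hydroxyls, the minor 3-prenyl and diprenyl products being removed by chromatography.

Step 6
Reactants: 10 2,4-dihydroxy-5-(3-methylbut-2-en-1-yl)benzaldehyde
Product: 12 7-hydroxy-2,2-dimethyl-2H-chromene-6-carbaldehyde, via o-quinone methide 11 (not isolated)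
Conditions: DDQ (1.1 equiv), PhMe, 80 °C, 1 h
Reagents that add atoms: none
Why: Biomimetic dehydrogenative cyclisation, in which DDQ abstracts the benzylic hydride of the prenyl group to give the o-quinone methide, and oxa-6π electrocyclisation onto the only neighbouring oxygen (4-OH) can give only the linear chromene, whose Z olefin is fixed by the ring.

Step 7
Reactants: 12 7-hydroxy-2,2-dimethyl-2H-chromene-6-carbaldehyde
Product: 13 7-(methoxymethoxy)-2,2-dimethyl-2H-chromene-6-carbaldehyde
Conditions: NaH (1.2 equiv), MOMCl (1.3 equiv), DMF, 0 °C to rt, 2 h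
Reagents that add atoms: chloromethyl methyl ether (MOMCl), COCCl
Why: Williamson etherification of the sodium phenolate masks the ortho phenol, which would otherwise deactivate the aldehyde as a phenolate in the aldol step and close onto the chalcone as a benzopyrylium under acid.

Step 8
Reactants: 8 1-[2-hydroxy-5-(3-hydroxy-3-methylbutyl)-3,6-bis(methoxymethoxy)phenyl]ethanone; 13 7-(methoxymethoxy)-2,2-dimethyl-2H-chromene-6-carbaldehyde
Product: 14 (E)-1-[2-hydroxy-5-(3-hydroxy-3-methylbutyl)-3,6-bis(methoxymethoxy)phenyl]-3-[7-(methoxymethoxy)-2,2-dimethyl-2H-chromen-6-yl]prop-2-en-1-one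
Conditions: KOH (50% aq., 10 equiv), EtOH, rt, 48 h; cold 10% citric acid work-up
Reagents that add atoms: none
Why: Claisen–Schmidt aldol condensation of the methyl ketone enolate with the non-enolisable aldehyde, the E olefin being set by E1cB dehydration under thermodynamic control, and the mild cold work-up keeping the 2'-hydroxychalcone from closing to the flavanone.

Step 9
Reactants: 14 (E)-1-[2-hydroxy-5-(3-hydroxy-3-methylbutyl)-3,6-bis(methoxymethoxy)phenyl]-3-[7-(methoxymethoxy)-2,2-dimethyl-2H-chromen-6-yl]prop-2-en-1-one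
Product: 17 target, via dimethyl acetal 15 (not isolated), via MOM-protected isoflavone 16 (not isolated)
Conditions: Tl(NO3)3·3H2O (1.1 equiv), MeOH/HC(OMe)3 3:1, 0 °C to rt, 2 h; filter TlNO3; then HCl (0.2 M in MeOH), rt, 1 h; then 2 M HCl (MeOH/H2O), 50 °C, 2 h
Reagents that add atoms: none
Why: Oxidative 1,2-aryl migration of a 2'-hydroxychalcone with thallium trinitrate, in which methoxythallation of the enone is followed by shift of the electron-rich ring B (para ring oxygen, ortho OMOM) from Cβ to Cα with loss of monovalent thallium to give racemic acetal 15, after which acid closes ring C through the single free phenol (placing O1 next to C8–O), eliminates methanol so that the transient stereocentre disappears, and cleaves the three MOM acetals, while the chromene olefin is expected to react more slowly because its C3 is neopentyl-like beside the gem-dimethyl carbon.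

## Compound list

1 | 1-(2,6-dihydroxyphenyl)ethanone | CC(=O)c1c(O)cccc1O | starting material
2 | potassium 3-acetyl-2,4-dihydroxyphenyl sulfate (not isolated) | CC(=O)c1c(O)ccc(OS(=O)(=O)[O-])c1O.[K+] | intermediate
3 | 1-(2,3,6-trihydroxyphenyl)ethanone | CC(=O)c1c(O)ccc(O)c1O | intermediate
4 | 1-[2-hydroxy-3,6-bis(methoxymethoxy)phenyl]ethanone | CC(=O)c1c(O)c(OCOC)ccc1OCOC | intermediate
5 | 1-[2-hydroxy-5-iodo-3,6-bis(methoxymethoxy)phenyl]ethanone | CC(=O)c1c(O)c(OCOC)cc(I)c1OCOC | intermediate
6 | 2-methylbut-3-en-2-ol | C=CC(C)(C)O | starting material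
7 | 4-(9-borabicyclo[3.3.1]nonan-9-yl)-2-methylbutan-2-ol (not isolated) | CC(C)(O)CCB1C2CCCC1CCC2 | intermediate
8 | 1-[2-hydroxy-5-(3-hydroxy-3-methylbutyl)-3,6-bis(methoxymethoxy)phenyl]ethanone | CC(=O)c1c(O)c(OCOC)cc(CCC(C)(C)O)c1OCOC | intermediate
9 | 2,4-dihydroxybenzaldehyde | O=Cc1ccc(O)cc1O | starting material
10 | 2,4-dihydroxy-5-(3-methylbut-2-en-1-yl)benzaldehyde | CC(C)=CCc1cc(C=O)c(O)cc1O | intermediate
11 | (3Z)-6-hydroxy-3-(3-methylbut-2-en-1-ylidene)-4-oxocyclohexa-1,5-diene-1-carbaldehyde, the o-quinone methide (not isolated) | CC(C)=C/C=C1\C(=O)C=C(O)C(C=O)=C1 | intermediate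
12 | 7-hydroxy-2,2-dimethyl-2H-chromene-6-carbaldehyde | CC1(C)C=Cc2cc(C=O)c(O)cc2O1 | intermediate
13 | 7-(methoxymethoxy)-2,2-dimethyl-2H-chromene-6-carbaldehyde | CC1(C)C=Cc2cc(C=O)c(OCOC)cc2O1 | intermediate
14 | (E)-1-[2-hydroxy-5-(3-hydroxy-3-methylbutyl)-3,6-bis(methoxymethoxy)phenyl]-3-[7-(methoxymethoxy)-2,2-dimethyl-2H-chromen-6-yl]prop-2-en-1-one | COCOc1cc2c(cc1/C=C/C(=O)c1c(O)c(OCOC)cc(CCC(C)(C)O)c1OCOC)C=CC(C)(C)O2 | intermediate
15 | racemic 1-[2-hydroxy-5-(3-hydroxy-3-methylbutyl)-3,6-bis(methoxymethoxy)phenyl]-3,3-dimethoxy-2-[7-(methoxymethoxy)-2,2-dimethyl-2H-chromen-6-yl]propan-1-one (not isolated) | COCOc1cc2c(cc1C(C(OC)OC)C(=O)c1c(O)c(OCOC)cc(CCC(C)(C)O)c1OCOC)C=CC(C)(C)O2 | intermediate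
16 | 6-(3-hydroxy-3-methylbutyl)-5,8-bis(methoxymethoxy)-3-[7-(methoxymethoxy)-2,2-dimethyl-2H-chromen-6-yl]-4H-chromen-4-one (not isolated) | COCOc1cc2c(cc1-c1coc3c(OCOC)cc(CCC(C)(C)O)c(OCOC)c3c1=O)C=CC(C)(C)O2 | intermediate
17 | 5,8-dihydroxy-6-(3-hydroxy-3-methylbutyl)-3-(7-hydroxy-2,2-dimethyl-2H-chromen-6-yl)-4H-chromen-4-one | CC(C)(O)CCc1cc(O)c2occ(-c3cc4c(cc3O)OC(C)(C)C=C4)c(=O)c2c1O | target

## Step count and risk

Total steps: 9. Longest linear sequence: 6 steps (1, 2, 3, 4, 8, 9). The ring B/D branch (5, 6, 7) joins at step 8.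

Three steps most likely to fail:

**Step 9.** Trivalent thallium may attack the electron-rich chromene olefin in competition with the enone, and the acid stage must spare the tertiary alcohol next to the freed 5-OH. The fallback sets out from 10, uses 8, and returns at 16; it carries ring D through the aryl shift in saturated form and restores the olefin afterwards.
- TsOH·H2O (cat.) in toluene at 80 °C closes the prenyl group of 10 onto the 4-OH to give 7-hydroxy-2,2-dimethylchromane-6-carbaldehyde F1.
- NaH/MOMCl in DMF gives 7-(methoxymethoxy)-2,2-dimethylchromane-6-carbaldehyde F2.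
- Claisen–Schmidt condensation of F2 with 8 (KOH, EtOH) gives the chromane chalcone F3.
- Tl(NO3)3·3H2O in MeOH/HC(OMe)3, now with no olefin other than the enone, gives the chromane dimethyl acetal F4.
- Catalytic TsOH·H2O in MeOH at rt closes ring C with the MOM groups kept and gives the chromane isoflavone F5.
- DDQ in dioxane at reflux removes the benzylic hydride at C4 of the chromane (para to the 7-OMOM oxygen) and gives 16, which goes through the last acid stage of step 9 to 17.

**Step 5.** The direct prenylation gives C5/C3 mixtures and over-alkylation, so the yield of 10 is modest. The fallback sets out from 9 and returns at 10. Br2 in AcOH at rt gives 5-bromo-2,4-dihydroxybenzaldehyde F6. Stille coupling of F6 with tributyl(3-methylbut-2-en-1-yl)stannane (Pd(PPh3)4, DMF, 90 °C) then places the prenyl group only where the bromine was and gives 10.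

**Step 1.** Elbs oxidations are low-yielding and the hydroxyquinol product is air-sensitive in base. The fallback sets out from 1 and returns at 3. Teuber oxidation of 1 with (KSO3)2NO (2.2 equiv) in aqueous KH2PO4/acetone at 0 °C gives 2-acetyl-3-hydroxy-1,4-benzoquinone F7. F7 is reduced in the same work-up with aqueous Na2S2O4 to 3.

## Further compounds

F1 | step 9 | 7-hydroxy-2,2-dimethylchromane-6-carbaldehyde | CC1(C)CCc2cc(C=O)c(O)cc2O1
F2 | step 9 | 7-(methoxymethoxy)-2,2-dimethylchromane-6-carbaldehyde | CC1(C)CCc2cc(C=O)c(OCOC)cc2O1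
F3 | step 9 | (E)-1-[2-hydroxy-5-(3-hydroxy-3-methylbutyl)-3,6-bis(methoxymethoxy)phenyl]-3-[7-(methoxymethoxy)-2,2-dimethylchroman-6-yl]prop-2-en-1-one | COCOc1cc2c(cc1/C=C/C(=O)c1c(O)c(OCOC)cc(CCC(C)(C)O)c1OCOC)CCC(C)(C)O2
F4 | step 9 | racemic 1-[2-hydroxy-5-(3-hydroxy-3-methylbutyl)-3,6-bis(methoxymethoxy)phenyl]-3,3-dimethoxy-2-[7-(methoxymethoxy)-2,2-dimethylchroman-6-yl]propan-1-one | COCOc1cc2c(cc1C(C(OC)OC)C(=O)c1c(O)c(OCOC)cc(CCC(C)(C)O)c1OCOC)CCC(C)(C)O2
F5 | step 9 | 6-(3-hydroxy-3-methylbutyl)-5,8-bis(methoxymethoxy)-3-[7-(methoxymethoxy)-2,2-dimethylchroman-6-yl]-4H-chromen-4-one | COCOc1cc2c(cc1-c1coc3c(OCOC)cc(CCC(C)(C)O)c(OCOC)c3c1=O)CCC(C)(C)O2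
F6 | step 5 | 5-bromo-2,4-dihydroxybenzaldehyde | O=Cc1cc(Br)c(O)cc1O
F7 | step 1 | 2-acetyl-3-hydroxycyclohexa-2,5-diene-1,4-dione | CC(=O)C1=C(O)C(=O)C=CC1=O
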